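(The numbers belong to no real substance, and the outcome is calculated.)

The decision is how to mix: charge everything at once, dose one partner, or run a tank.

    starting material + initiating radical → capped initiator + first chain carrier (k1 = 33000 M⁻¹ s⁻¹)
    initiator → 2 initiating radical (k2 = 0.058 h⁻¹)
    reagent + first chain carrier ⇌ target + second chain carrier (K3 = 1.2, k3 = 1.5 × 10⁶ M⁻¹ h⁻¹)
    starting material + second chain carrier → by-product + first chain carrier (k4 = 3.3 × 10⁶ M⁻¹ h⁻¹)
    2 second chain carrier → ended chains A (k5 = 9 × 10⁷ M⁻¹ s⁻¹)
    starting material + target → side product (k6 = 0.024 M⁻¹ h⁻¹)
    second chain carrier + radical scavenger → ended chains B (k7 = 3.9 × 10⁶ M⁻¹ s⁻¹)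
    starting material + protic impurity → quenched substrate (k8 = 0.65 M⁻¹ h⁻¹)

| flask | starting material | reagent | protic impurity | initiator | radical scavenger | remark | time |
|---|---|---|---|---|---|---|---|
| autumn | 0.43 M | 0.559 M | 0.0430 M | 21 mM | 2.1 mM | a single well-mixed tank run continuously and read at steady state, 5.0 d in it on average |  |
| dusk | 0.43 M | 0.559 M | 0.0430 M | 21 mM | 2.1 mM | a closed flask charged with all of it at once and left for 5.0 d | 5.0 d |
| spring | 0.43 M | 0.559 M (fed, over 2.50 d) | 0.0430 M | 21 mM | 2.1 mM | a stirred flask in which reagent is dosed at a steady rate over 2.50 d without added volume, worked up at 5.0 d | 5.0 d |
| noon | 0.43 M (fed, over 2.50 d) | 0.559 M | 0.0430 M | 21 mM | 2.1 mM | all but starting material at the start; starting material goes in evenly over 2.50 d, the run ends at 5.0 d | 5.0 d |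

1. the set-up with the highest share of target in all that became target or side product, at the outlet or at the end ("none" if the first two lie within 2 percentage points) (autumn / dusk / spring / noon / none)
2. share of target in all that became target or side product, at the outlet or at the end, autumn
3. share of target in all that became target or side product, at the outlet or at the end, dusk
4. share of target in all that became target or side product, at the outlet or at the end, spring
5. share of target in all that became target or side product, at the outlet or at the end, noon

- percent here means starting material units held: one side product counts as two
- for a step with 2 of a species take k times the square, and two of it per event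
- the stated concentrations are those of everything mixed, before any reaction; amounts are the same in each set-up
- the feed brings no volume worth counting
- run time (dusk): 5.0 d

First, how fast can the chain run? Radicals arrive at 2·k2·N, with N the initiator concentration, and leave in pairs from the second chain carrier. That carrier therefore holds at y = sqrt(k2·N/k5). Starting material then falls on a chain clock c = k4·y, which is 0.202 h⁻¹ at the charge, a life of 4.94 h. This clock decays at k2/2, so the initiator charge can pay for n = 2·c/k2 = 6.98 turnovers of starting material. In dusk the life is shorter than the initiator half-life of 12.0 h, so the chain there runs while its initiator lasts.

Second, what does the side step get meanwhile? Starting material has two exits, the chain clock c and a side clock k6 times the target concentration. For dusk, the chain clock over the side clock at full target, c/(k6·cA), is 19.6, and this is the race ratio Q, a kind of selectivity factor. Target stands on average at half its final level, but each side product holds two units. These two factors cancel, so the reckoning made here commits to a share of Q over one plus Q, 95.1%, for dusk.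

Third, can another recipe beat that? The tank holds its initiator at cN/(1+k2·τ), with τ the mean stay, and so has a clock of 0.0717 h⁻¹. The last of a dose meets a clock of 0.0355 h⁻¹. Dusk's opening clock is faster than both, so this reckoning picks dusk.

The forecast also picks dusk, reasoning that “Each of the other modes keeps starting material and target together for longer”. It gives 95% for dusk, 89.5% for spring, 83% for autumn and 79% for noon.

The simulation gives 95.2% for dusk, 90.4% for spring, 83.1% for autumn and 82.0% for noon, and the best set-up is dusk.

Noon closes its feed with a race ratio Q of 3.44, and Q over one plus Q then reads 77.5% against noon's 82.0%. A neighbour of noon, charged with 0.26 M of starting material, keeps the same chain clock, but its side clock is reckoned on the smaller charge. Its ratio is 5.69, higher than noon's, and Q over one plus Q reads 85.1%. That neighbour ends with 72.1% as target and 8.68% as side product, a share of 89.2%.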